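## The problem

Target 13 is a trans-2,3-disubstituted 2,3-dihydrobenzofuran. Ring B (O1, C2, C3, C3a, C7a) is fused to ring A, which carries an allyl group at C5 and a methoxy group at C7. C2 bears ring C (4-hydroxy-3-methoxyphenyl), and C3 bears a CH2–O link to ring D, a second 4-allyl-2-methoxyphenyl unit. Ring A and ring D are both eugenol and ring C with its benzylic carbon is vanillin, so the only skeletal C–C bonds to be made are C2–C3 and C3–C3a; the rest is C–O chemistry. The two adjacent stereocentres are C2 (S) and C3 (R). C2 is a non-acidic benzylic ether methine and must be set absolutely by a catalyst. C3 has no acidifying group in the target, so it can be corrected only while its exocyclic carbon is still a carbonyl; at that stage C2 can drive it to trans thermodynamically. The two terminal allyl groups rule out hydrogenolysis, strongly basic conditions that would move the double bonds into conjugation, and electrophilic oxidants. The free phenol is para to the C2–O1 bond, which can open to a quinone methide under strong acid or base, so it stays masked until a near-neutral final step. The enabling feature is that C2 is both benzylic to ring C and bonded to O1, and lies five atoms from C3 along C3–C3a–C7a–O1–C2. In a vanillyl ether of ring A, the C2–H bonds are therefore the most activated ones and the only ones a carbene at C3 can reach.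

## Retrosynthesis

**13 from 12 (O–Si).** The ring C phenol is carried as a triisopropylsilyl ether and released last from 12. A benzyl ether is excluded because hydrogenolysis would saturate both allyl groups. The triisopropylsilyl group is preferred to tert-butyldimethylsilyl because the phenolic silyl ether has to survive an amidine base and two phenoxide-generating etherifications. Fluoride buffered with acetic acid is asked to remove it without opening ring B.

**12 from 11 and 1 (CH2–O of ring D).** The alkyl C–O bond is cut, not the aryl C–O bond, since ring D is electron-rich and offers no handle for nucleophilic aromatic substitution. This returns eugenol 1 and the primary alcohol 11. The forward reaction is a Mitsunobu etherification at a primary carbon, which touches neither stereocentre.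

**11 from 10 from 9 (oxidation level and C3 configuration).** The hydroxymethyl group is traced to an ethyl ester. The ester is the one device in the route that makes C3 epimerisable. The trans ester 10 comes from the cis ester 9 by base equilibration, in which the fixed C2 centre dictates C3. The forward steps must reduce an ester without touching the alkenes or the silyl ether.

**9 from 8 (C2–C3, ring B).** This is the strategic cut. Cutting C3–C3a instead would need a placeholder on ring A or an aryl C–H functionalisation. Cutting O1–C2 would need an acyclic anti stereodiad and a later substitution at a benzylic carbon prone to ionise. Cutting C2–C3 gives the aryl diazoacetate 8, which has no ring B and no stereocentre and is assembled from flat pieces. The forward reaction has to create both centres and the ring in one catalytic event: a dirhodium carboxylate-catalysed enantioselective 1,5 C–H insertion.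

**8 from 6 and 7 (aryl–C of the diazoacetate).** The bond between C3a and the diazo carbon is made by palladium-catalysed coupling of the aryl iodide 6 with ethyl diazoacetate 7, which keeps the diazo group. The alternative, diazo transfer to an arylacetic ester, would first require homologation of eugenol at the ortho position and is longer. The ethyl ester is chosen because 7 is the commercial reagent.

**6 from 2 and 5 (benzylic C–O).** The vanillyl ether is cut at the benzylic C–O bond to the iodophenol 2 and the benzylic alcohol 5. A Mitsunobu reaction is preferred to alkylation with the corresponding benzylic chloride, because that electron-rich chloride is labile and carbonate in a dipolar solvent threatens the aryl silyl ether.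

**2 from 1; 5 from 4 from 3.** Iodophenol 2 is eugenol 1 iodinated at the one free position ortho to the hydroxyl group. Alcohol 5 is vanillin 3 after silylation (4) and hydride reduction.

## Roads not taken

**Alternative 1:** Ring B is taken as the flat benzofuran A1 (5-bromo-7-methoxybenzofuran). The C3 side-chain carbon is added as the carbene carbon of 7 across C2=C3, and the C2–aryl bond is made afterwards by opening the cyclopropane. The key step uses CuOTf with 2,2′-isopropylidenebis[(4R)-4-tert-butyl-2-oxazoline] and gives the exo cyclopropane A2 with C3 as in the target.
- Merits: the metal is cheap and copper bis(oxazoline) cyclopropanation of electron-rich C=C bonds is a robust reaction class. Opening the donor–acceptor cyclopropane at the oxygen-bearing carbon would bring ring C in trans to the C3 substituent directly, so no epimerisation step is needed. In that respect it is better than the chosen plan.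
- Weak points: the opened product A3 carries CH2CO2Et at C3, one carbon more than the CH2–O the target needs. The carboxyl carbon would have to be excised and replaced by oxygen, a multi-step degradation next to a stereocentre. The cation at C2 formed during opening can instead lose the C3 proton and aromatise to a benzofuran, erasing both centres. The bromine is a placeholder that must later be exchanged for allyl.
- Comparison: the chosen plan has to set an epimerisation step against the direct trans outcome here. In return its key step delivers the C3 substituent with the correct carbon count and a directly reducible oxidation level, and ring A carries its allyl group from the start.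

**Alternative 2:** Ring A is built de novo. The homopropargylic alcohol A4, with both centres already in place, is converted into the (CO)5Cr alkoxy(1-methoxyvinyl)carbene complex A5. On warming, the tethered alkyne and one CO insert and the dienylketene electrocyclises (Dötz benzannulation), forming C3a–C7a, C4–C5 and C5–C6 and closing rings A and B together to give phenol A6.
- Merits: both stereocentres are fixed in an acyclic precursor, so the product is trans from the outset. Ring D is already attached, and only three operations remain after the key step. In convergence and in freedom from an epimerisation step this road is at least as good as the chosen one.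
- Weak points: chromium is stoichiometric. Making A5 means acylating or exchanging onto a hindered secondary benzylic alkoxide, and α-alkoxyvinyl carbene complexes are delicate. A4 itself needs an anti-selective asymmetric construction of several steps. The benzannulation leaves a hydroxyl group at C5 where the allyl group belongs, so a sulfonylation and a cross-coupling are added.
- Comparison: the chosen plan sets a catalytic metal, an achiral precursor made in five steps and a ring A bought complete against the substrate-defined stereochemistry of this road.

**Alternative 3:** The C3–C3a bond is made by 1,2-shift. The enantiopure (2S)-flavanone A7 is treated with PhI(OAc)2 and H2SO4 in trimethyl orthoformate. The enol ether is iodinated at C3 and the ring A carbon migrates from C4 to C3, contracting the pyranone to ring B with the old C4 as a methyl ester, giving the trans ester A8.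
- Merits: C2 is retained and the trans ester forms directly. No diazo compound is handled and flavanone chemistry scales well. On these points it is better than the chosen plan.
- Weak points: a flavanone with an oxygenated ring C loses optical purity easily by reversible ring opening, which is why ring C must be carried as the electron-poor tosylate. Under the contraction conditions, migration of the C2 aryl group and dehydrogenation to the flavone compete. An allyl group would not survive the hypervalent iodine reagent, so bromine stands in for it and must be exchanged by cross-coupling in the presence of an aryl tosylate. Removing the tosylate at the end needs strong base or a dissolving metal next to a C2–O1 bond that can open.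
- Comparison: the step count is similar or longer. The chosen plan pays with an epimerisation and a diazo intermediate. It gains catalyst control of C2 in the ring-forming step itself, both allyl groups in place from the start, and a final deprotection under buffered fluoride.

Key step: step 6

Assumption: dirhodium catalysts with N-phthaloyl-(S)-amino acid ligands are taken to give (2R)-cis esters from 2-benzyloxyphenyl diazoacetates, as in the closest cases. The (2S) target is therefore assigned to the (R)-tert-leucinate complex Rh2(R-PTTL)4. If the vanillyl ether reverses the sense, Rh2(S-PTTL)4 is used with nothing else changed.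

## Route

Step 1
Reactants: 1 eugenol (4-allyl-2-methoxyphenol)
Product: 2 4-allyl-2-iodo-6-methoxyphenol
Conditions: I2, KI, NaHCO3, THF/H2O, 0 °C to rt
Reagents that add atoms: iodine, II
Why: Electrophilic aromatic iodination of the phenoxide; the para position is blocked by the allyl group, so the only position activated by the hydroxyl group is C6, and triiodide is too weak an electrophile to add to the isolated terminal alkene.

Step 2
Reactants: 3 vanillin (4-hydroxy-3-methoxybenzaldehyde)
Product: 4 3-methoxy-4-(triisopropylsilyloxy)benzaldehyde
Conditions: iPr3SiCl, imidazole, DMF, rt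
Reagents that add atoms: chlorotriisopropylsilane, CC(C)[Si](Cl)(C(C)C)C(C)C
Why: Standard imidazole-mediated silylation of a phenol; the aldehyde is inert.

Step 3
Reactants: 4 3-methoxy-4-(triisopropylsilyloxy)benzaldehyde
Product: 5 [3-methoxy-4-(triisopropylsilyloxy)phenyl]methanol
Conditions: NaBH4, MeOH/THF, 0 °C
Reagents that add atoms: none
Why: Borohydride reduction of an aromatic aldehyde; the hindered aryl silyl ether should be stable to brief exposure at 0 °C.

Step 4
Reactants: 2 4-allyl-2-iodo-6-methoxyphenol; 5 [3-methoxy-4-(triisopropylsilyloxy)phenyl]methanol
Product: 6 5-allyl-1-iodo-3-methoxy-2-{[3-methoxy-4-(triisopropylsilyloxy)phenyl]methoxy}benzene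
Conditions: PPh3, DIAD, THF, 0 °C to rt
Reagents that add atoms: none
Why: Mitsunobu etherification; the ortho-iodophenol is acidic enough to protonate the betaine and the primary benzylic oxyphosphonium ion is displaced readily, without the free base or labile benzylic halide that would endanger the silyl ether.

Step 5
Reactants: 6 5-allyl-1-iodo-3-methoxy-2-{[3-methoxy-4-(triisopropylsilyloxy)phenyl]methoxy}benzene; 7 ethyl diazoacetate
Product: 8 ethyl 2-diazo-2-(5-allyl-3-methoxy-2-{[3-methoxy-4-(triisopropylsilyloxy)phenyl]methoxy}phenyl)acetate
Conditions: Pd(PPh3)4 (5 mol %), Et3N, Bu4NBr, MeCN, rt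
Reagents that add atoms: none
Why: Palladium-catalysed cross-coupling of an aryl iodide with an acceptor diazo compound with retention of the diazo group: oxidative addition to zerovalent palladium, C-palladation of deprotonated 7 and reductive elimination occur at room temperature before N2 is lost; the mild temperature should leave the allyl group unengaged.

Step 6
Reactants: 8 ethyl 2-diazo-2-(5-allyl-3-methoxy-2-{[3-methoxy-4-(triisopropylsilyloxy)phenyl]methoxy}phenyl)acetate
Product: 9 ethyl (2S,3R)-5-allyl-7-methoxy-2-[3-methoxy-4-(triisopropylsilyloxy)phenyl]-2,3-dihydrobenzofuran-3-carboxylate (cis)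
Conditions: Rh2(R-PTTL)4 [dirhodium tetrakis(N-phthaloyl-(R)-tert-leucinate)] (1 mol %), toluene, −60 °C, slow addition of 8, 0.01 M
Reagents that add atoms: none
Why: The dirhodium carboxylate takes up the diazo carbon of 8, N2 leaves, and the rhodium-bound donor/acceptor carbene at C3 inserts into one of the two C2–H bonds of the vanillyl ether in a concerted, asynchronous three-centre step, in which the positive charge building on C2 is carried by O1 and by the electron-rich ring C. The closest known reaction type is the dirhodium carboxylate-catalysed enantioselective intramolecular C–H insertion of 2-benzyloxyphenyl diazoacetates, which gives cis-2-aryl-2,3-dihydrobenzofuran-3-carboxylates. Ring B closes by 1,5 insertion: the new C2–C3 bond completes the five-membered array C3–C3a–C7a–O1–C2, and the other closures open to this tether, a four-membered oxonium ylide at O1 or a seven-membered attack on ring C, are less favourable. C2 is set by the catalyst, whose phthalimido walls make the two enantiotopic benzylic hydrogens unequal, so that the hydrogen whose replacement gives (2S) reacts (see the assumption before the steps). C3 is set in the same event: ester and aryl group end cis because the hydrogen is delivered to C3 with the aryl group turned away from the carboxylate ligands, and this kinetic outcome is corrected in step 7. The step needs chemoselectivity for the benzylic C–H bond over the alkenes and over carbene dimerisation. The allyl group of the same molecule is meta to the carbene carbon and cannot reach it, while intermolecular cyclopropanation and dimerisation are second order and are held back by slow addition at high dilution. The doubly activated C–H bond should react at −60 °C, and the remote silyl ether and methoxy groups offer no competing C–H bond within reach.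

Step 7
Reactants: 9 ethyl (2S,3R)-5-allyl-7-methoxy-2-[3-methoxy-4-(triisopropylsilyloxy)phenyl]-2,3-dihydrobenzofuran-3-carboxylate (cis)
Product: 10 ethyl (2S,3S)-5-allyl-7-methoxy-2-[3-methoxy-4-(triisopropylsilyloxy)phenyl]-2,3-dihydrobenzofuran-3-carboxylate (trans)
Conditions: DBU (1 equiv), dry toluene, rt
Reagents that add atoms: none
Why: Thermodynamic epimerisation through the ester enolate at C3; the trans isomer relieves the eclipsing of aryl and ester groups on the nearly flat five-membered ring, C2 has no acidic hydrogen and is untouched, and anhydrous non-nucleophilic base spares the aryl silyl ether and the allyl groups.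

Step 8
Reactants: 10 ethyl (2S,3S)-5-allyl-7-methoxy-2-[3-methoxy-4-(triisopropylsilyloxy)phenyl]-2,3-dihydrobenzofuran-3-carboxylate (trans)
Product: 11 [(2S,3R)-5-allyl-7-methoxy-2-[3-methoxy-4-(triisopropylsilyloxy)phenyl]-2,3-dihydrobenzofuran-3-yl]methanol (trans)
Conditions: iBu2AlH (2.5 equiv), CH2Cl2, −78 to 0 °C; aqueous potassium sodium tartrate
Reagents that add atoms: none
Why: Ester reduction to the primary alcohol with an aluminium hydride; terminal alkenes are not hydroaluminated at these temperatures, and the non-basic medium leaves C3 and the silyl ether alone (the descriptor at C3 changes only because the substituent priorities change).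

Step 9
Reactants: 11 [(2S,3R)-5-allyl-7-methoxy-2-[3-methoxy-4-(triisopropylsilyloxy)phenyl]-2,3-dihydrobenzofuran-3-yl]methanol; 1 eugenol
Product: 12 (2S,3R)-5-allyl-3-[(4-allyl-2-methoxyphenoxy)methyl]-7-methoxy-2-[3-methoxy-4-(triisopropylsilyloxy)phenyl]-2,3-dihydrobenzofuran
Conditions: PPh3, DIAD, THF, 0 °C to rt
Reagents that add atoms: none
Why: Mitsunobu etherification of a primary alcohol with a phenol of suitable acidity; substitution occurs at the CH2 group, so neither stereocentre is involved.

Step 10
Reactants: 12 (2S,3R)-5-allyl-3-[(4-allyl-2-methoxyphenoxy)methyl]-7-methoxy-2-[3-methoxy-4-(triisopropylsilyloxy)phenyl]-2,3-dihydrobenzofuran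
Product: 13 4-[(2S,3R)-5-allyl-3-[(4-allyl-2-methoxyphenoxy)methyl]-7-methoxy-2,3-dihydrobenzofuran-2-yl]-2-methoxyphenol (target)
Conditions: Bu4NF, AcOH, THF, 0 °C
Reagents that add atoms: none
Why: Fluoride cleavage of the aryl silyl ether; the acetic acid buffer keeps the liberated phenoxide protonated, so the para C2–O1 bond should not open to a quinone methide.

## Compound list

1 | eugenol (4-allyl-2-methoxyphenol) | C=CCc1ccc(O)c(OC)c1 | starting material
2 | 4-allyl-2-iodo-6-methoxyphenol | C=CCc1cc(I)c(O)c(OC)c1 | intermediate
3 | vanillin | COc1cc(C=O)ccc1O | starting material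
4 | 3-methoxy-4-(triisopropylsilyloxy)benzaldehyde | COc1cc(C=O)ccc1O[Si](C(C)C)(C(C)C)C(C)C | intermediate
5 | [3-methoxy-4-(triisopropylsilyloxy)phenyl]methanol | COc1cc(CO)ccc1O[Si](C(C)C)(C(C)C)C(C)C | intermediate
6 | 5-allyl-1-iodo-3-methoxy-2-{[3-methoxy-4-(triisopropylsilyloxy)phenyl]methoxy}benzene | C=CCc1cc(I)c(OCc2ccc(O[Si](C(C)C)(C(C)C)C(C)C)c(OC)c2)c(OC)c1 | intermediate
7 | ethyl diazoacetate | CCOC(=O)C=[N+]=[N-] | starting material
8 | ethyl 2-diazo-2-(5-allyl-3-methoxy-2-{[3-methoxy-4-(triisopropylsilyloxy)phenyl]methoxy}phenyl)acetate | CCOC(=O)C(=[N+]=[N-])c1cc(CC=C)cc(OC)c1OCc1ccc(O[Si](C(C)C)(C(C)C)C(C)C)c(OC)c1 | intermediate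
9 | ethyl (2S,3R)-5-allyl-7-methoxy-2-[3-methoxy-4-(triisopropylsilyloxy)phenyl]-2,3-dihydrobenzofuran-3-carboxylate (cis) | CCOC(=O)[C@@H]1c2cc(CC=C)cc(OC)c2O[C@@H]1c1ccc(O[Si](C(C)C)(C(C)C)C(C)C)c(OC)c1 | intermediate
10 | ethyl (2S,3S)-5-allyl-7-methoxy-2-[3-methoxy-4-(triisopropylsilyloxy)phenyl]-2,3-dihydrobenzofuran-3-carboxylate (trans) | CCOC(=O)[C@H]1c2cc(CC=C)cc(OC)c2O[C@@H]1c1ccc(O[Si](C(C)C)(C(C)C)C(C)C)c(OC)c1 | intermediate
11 | [(2S,3R)-5-allyl-7-methoxy-2-[3-methoxy-4-(triisopropylsilyloxy)phenyl]-2,3-dihydrobenzofuran-3-yl]methanol (trans) | OC[C@H]1c2cc(CC=C)cc(OC)c2O[C@@H]1c1ccc(O[Si](C(C)C)(C(C)C)C(C)C)c(OC)c1 | intermediate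
12 | (2S,3R)-5-allyl-3-[(4-allyl-2-methoxyphenoxy)methyl]-7-methoxy-2-[3-methoxy-4-(triisopropylsilyloxy)phenyl]-2,3-dihydrobenzofuran | C=CCc1ccc(OC[C@H]2c3cc(CC=C)cc(OC)c3O[C@@H]2c2ccc(O[Si](C(C)C)(C(C)C)C(C)C)c(OC)c2)c(OC)c1 | intermediate
13 | 4-[(2S,3R)-5-allyl-3-[(4-allyl-2-methoxyphenoxy)methyl]-7-methoxy-2,3-dihydrobenzofuran-2-yl]-2-methoxyphenol | C=CCc1ccc(OC[C@H]2c3cc(CC=C)cc(OC)c3O[C@@H]2c2ccc(O)c(OC)c2)c(OC)c1 | target

## Step count and risks

Total: 10 steps. Longest linear sequence: 9 steps (vanillin 3 through steps 2, 3, 4, 5, 6, 7, 8, 9 and 10). The eugenol branch joins at step 4 after one step.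

**Step 6 (key step).** The most likely failure is erosion of enantioselectivity. The C2–H bond is activated by both O1 and a strongly donating aryl group, so the transition state is early and the catalyst pocket may discriminate the two benzylic hydrogens less well than with plain benzyl ethers. Intermolecular capture of the carbene by an allyl group is a second concern if addition is too fast. The fallback replaces catalyst control by separation of diastereomers. It sets out from alcohol 11 of insufficient enantiomeric purity, in the limit racemic material made with Rh2(OAc)4 in step 6 and carried through steps 7 and 8. Acylation with (1S)-camphanic chloride, Et3N and DMAP in CH2Cl2 should give the (1S)-camphanate of 11 F1 together with the (1S)-camphanate of the enantiomer of 11 F2. These are separated by crystallisation or chromatography. Reductive cleavage of F1 with iBu2AlH in CH2Cl2 at −78 °C, which avoids base, returns to the route at 11 as a single enantiomer.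

**Step 5.** Oxidative addition to the ortho-alkoxy, electron-rich aryl iodide may be slower than palladium-mediated decomposition of 7 to carbene dimers, and palladium hydride formed along the way could move the allyl double bond into conjugation. The fallback builds the diazo ester in two classical steps. It sets out from 6: cross-coupling with the Reformatsky reagent BrZnCH2CO2Et under Pd(dba)2 with Q-Phos in THF should give the ethyl arylacetate F3. Regitz diazo transfer with 4-acetamidobenzenesulfonyl azide and DBU in MeCN then comes back to the route at 8.

**Step 7.** The C3 enolate has the O1 phenoxide as a β-leaving group, so E1cB ring opening can compete with simple reprotonation. This would consume material or, on reclosure, erode the configuration at C2; equilibration may also stop short of completion. The fallback moves the epimerisation to the aldehyde oxidation level, where a tertiary amine suffices. It sets out from 9: reduction with iBu2AlH should give the cis alcohol F4. Oxidation with Dess–Martin periodinane in CH2Cl2 gives the cis aldehyde F5, which is equilibrated in the same flask with Et3N to the trans aldehyde F6. NaBH4 in MeOH at 0 °C then returns to the route at 11.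

**Step 9.** Substitution at the β-branched primary carbon may be slow, leaving room for elimination of the activated alcohol towards an exocyclic alkene or for alkylation of the reduced azodicarboxylate. The fallback separates activation from displacement. It sets out from 11: MsCl and Et3N in CH2Cl2 at 0 °C give the mesylate F7. Displacement with eugenol 1 and K2CO3 in DMF at 50 °C, which the triisopropylsilyl ether should tolerate, comes back to the route at 12.

## Further compounds

F1 | step 6 | (1S)-camphanate of 11, [(2S,3R)-5-allyl-7-methoxy-2-[3-methoxy-4-(triisopropylsilyloxy)phenyl]-2,3-dihydrobenzofuran-3-yl]methyl (1S,4R)-4,7,7-trimethyl-3-oxo-2-oxabicyclo[2.2.1]heptane-1-carboxylate | CC1(C)[C@@]2(C)CC[C@@]1(OC2=O)C(=O)OC[C@H]1c2cc(CC=C)cc(OC)c2O[C@@H]1c1ccc(O[Si](C(C)C)(C(C)C)C(C)C)c(OC)c1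
F2 | step 6 | (1S)-camphanate of the enantiomer of 11, the (2R,3S) diastereomer of F1 | CC1(C)[C@@]2(C)CC[C@@]1(OC2=O)C(=O)OC[C@@H]1c2cc(CC=C)cc(OC)c2O[C@H]1c1ccc(O[Si](C(C)C)(C(C)C)C(C)C)c(OC)c1
F3 | step 5 | ethyl 2-(5-allyl-3-methoxy-2-{[3-methoxy-4-(triisopropylsilyloxy)phenyl]methoxy}phenyl)acetate | CCOC(=O)Cc1cc(CC=C)cc(OC)c1OCc1ccc(O[Si](C(C)C)(C(C)C)C(C)C)c(OC)c1
F4 | step 7 | [(2S,3S)-5-allyl-7-methoxy-2-[3-methoxy-4-(triisopropylsilyloxy)phenyl]-2,3-dihydrobenzofuran-3-yl]methanol (cis) | OC[C@@H]1c2cc(CC=C)cc(OC)c2O[C@@H]1c1ccc(O[Si](C(C)C)(C(C)C)C(C)C)c(OC)c1
F5 | step 7 | (2S,3R)-5-allyl-7-methoxy-2-[3-methoxy-4-(triisopropylsilyloxy)phenyl]-2,3-dihydrobenzofuran-3-carbaldehyde (cis) | O=C[C@@H]1c2cc(CC=C)cc(OC)c2O[C@@H]1c1ccc(O[Si](C(C)C)(C(C)C)C(C)C)c(OC)c1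
F6 | step 7 | (2S,3S)-5-allyl-7-methoxy-2-[3-methoxy-4-(triisopropylsilyloxy)phenyl]-2,3-dihydrobenzofuran-3-carbaldehyde (trans) | O=C[C@H]1c2cc(CC=C)cc(OC)c2O[C@@H]1c1ccc(O[Si](C(C)C)(C(C)C)C(C)C)c(OC)c1
F7 | step 9 | [(2S,3R)-5-allyl-7-methoxy-2-[3-methoxy-4-(triisopropylsilyloxy)phenyl]-2,3-dihydrobenzofuran-3-yl]methyl methanesulfonate | CS(=O)(=O)OC[C@H]1c2cc(CC=C)cc(OC)c2O[C@@H]1c1ccc(O[Si](C(C)C)(C(C)C)C(C)C)c(OC)c1
A1 | alternative 1 | 5-bromo-7-methoxybenzofuran | COc1cc(Br)cc2ccoc12
A2 | alternative 1 | ethyl exo-5-bromo-3-methoxy-1a,6b-dihydro-1H-cyclopropa[b]benzofuran-1-carboxylate, benzofuran C3 configured as in the target | CCOC(=O)[C@@H]1[C@H]2c3cc(Br)cc(OC)c3O[C@@H]12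
A3 | alternative 1 | ethyl 2-[(2S,3S)-5-bromo-7-methoxy-2-[3-methoxy-4-(triisopropylsilyloxy)phenyl]-2,3-dihydrobenzofuran-3-yl]acetate (trans) | CCOC(=O)C[C@H]1c2cc(Br)cc(OC)c2O[C@@H]1c1ccc(O[Si](C(C)C)(C(C)C)C(C)C)c(OC)c1
A4 | alternative 2 | 2-[(4-allyl-2-methoxyphenoxy)methyl]-1-[4-(tert-butyldimethylsilyloxy)-3-methoxyphenyl]but-3-yn-1-ol, both centres as in the target | C=CCc1ccc(OC[C@@H](C#C)[C@H](O)c2ccc(O[Si](C)(C)C(C)(C)C)c(OC)c2)c(OC)c1
A5 | alternative 2 | pentacarbonylchromium alkoxy(1-methoxyvinyl)carbene complex, (CO)5Cr=C(OR)C(OMe)=CH2 with OR the alkoxide of A4 | C=CCc1ccc(OC[C@@H](C#C)[C@H](OC(=[Cr](=C=O)(=C=O)(=C=O)(=C=O)=C=O)C(OC)=C)c2ccc(O[Si](C)(C)C(C)(C)C)c(OC)c2)c(OC)c1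
A6 | alternative 2 | (2S,3R)-3-[(4-allyl-2-methoxyphenoxy)methyl]-2-[4-(tert-butyldimethylsilyloxy)-3-methoxyphenyl]-7-methoxy-2,3-dihydrobenzofuran-5-ol (trans) | C=CCc1ccc(OC[C@H]2c3cc(O)cc(OC)c3O[C@@H]2c2ccc(O[Si](C)(C)C(C)(C)C)c(OC)c2)c(OC)c1
A7 | alternative 3 | (2S)-6-bromo-8-methoxy-2-[3-methoxy-4-(p-tolylsulfonyloxy)phenyl]chroman-4-one | O=C1C[C@@H](c2ccc(OS(=O)(=O)c3ccc(C)cc3)c(OC)c2)Oc2c(OC)cc(Br)cc21
A8 | alternative 3 | methyl (2S,3S)-5-bromo-7-methoxy-2-[3-methoxy-4-(p-tolylsulfonyloxy)phenyl]-2,3-dihydrobenzofuran-3-carboxylate (trans) | COC(=O)[C@H]1c2cc(Br)cc(OC)c2O[C@@H]1c1ccc(OS(=O)(=O)c3ccc(C)cc3)c(OC)c1
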